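**Retrosynthetic overview**

1. Numbering (target skeleton): seven-membered ring C1 (side chain), C2, C3 (OH), C4 (=CH2), C5, C9, C10 (OH); cyclopentene C5–C6–C7=C8(CH3)–C9; side chain Cα(CH3)–C1'(OAc)–C2'–C3'(OH)–C(CH3)=CH2. The strategy rests on the cis relationship, on the seven-membered ring, between the C10 hydroxyl and the C1–Cα bond.
2. Side chain: C3'–OH by CBS reduction and C1'–C2' by a Felkin-selective Mukaiyama aldol on a Cα-methyl aldehyde. The aldehyde comes from the cis-fused γ-lactone O(C10)–C1'–Cα–C1–C10, whose Cα is fixed by kinetic protonation.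
3. Key disconnection C1–Cα: a bromoacetal (C1'–Cα) hung on the C10 oxygen closes 5-exo onto C1 of the C1=C2 alkene (Ueno–Stork). This five-membered acetal ring is the third ring formed and is opened again later.
4. Seven-membered ring (second ring): ring-closing metathesis forming C1=C2 between a C10 vinyl carbinol and a C3 alkenyl carbinol. C3 comes from a catalytic asymmetric alkenylzinc addition to a C4-methylidene aldehyde.
5. Cyclopentene (first ring, from 3-ethoxycyclopent-2-en-1-one): CuH asymmetric conjugate reduction sets C5, enolate aldol with acrolein sets C9 and C10, and enol triflate methylation gives C7=C8–CH3.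

Key step: step 14

Assumption: in the reagent-controlled steps (3, 9, 24) the catalyst antipode named is the one expected from the accepted models to give the drawn configuration; the route commits to the drawn configurations, and the other antipode is used if the sense proves opposite.
Note: descriptors on intermediates refer to the skeleton numbering above (CIP labels at C5 and C9 change with the substituents, the spatial arrangement does not).

**Route**

Step 1
Reactants: 1 3-ethoxycyclopent-2-en-1-one; 2 methyl acetate
Product: 5 3-(2-hydroxyethyl)cyclopent-2-en-1-one, via ester adduct 3 (not isolated), via diol enol ether 4 (not isolated)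
Conditions: 2, LiN(iPr)2, THF, −78 °C; then 1; LiAlH4, −78 to 0 °C; 2 M HCl (aq), rt
Reagents that add atoms: methyl acetate, COC(C)=O; water, O
Why: Stork–Danheiser transposition: the ester enolate adds 1,2 to the vinylogous ester, the ester is reduced in the same flask, and acid hydrolysis of the enol ether with loss of the tertiary hydroxyl gives the 3-substituted enone; no stereocentre is formed.

Step 2
Reactants: 5 3-(2-hydroxyethyl)cyclopent-2-en-1-one; 6 chlorotriethylsilane
Product: 7 3-[2-(triethylsilyloxy)ethyl]cyclopent-2-en-1-one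
Conditions: TESCl, imidazole, CH2Cl2, 0 °C to rt
Reagents that add atoms: chlorotriethylsilane, CC[Si](Cl)(CC)CC
Why: Standard silylation of a primary alcohol; the primary TES ether is chosen because it can later be oxidised directly to the aldehyde (step 7).

Step 3
Reactants: 7 3-[2-(triethylsilyloxy)ethyl]cyclopent-2-en-1-one; 8 acrolein
Product: 11 anti aldol (2S,3R)-2-[(1S)-1-hydroxyprop-2-en-1-yl]-3-[2-(triethylsilyloxy)ethyl]cyclopentan-1-one, via diphenylsilyl bis-enol ether 9 (not isolated), via lithium enolate 10 (not isolated)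
Conditions: CuCl (5 mol %), NaOtBu (5 mol %), (S)-p-tol-BINAP (5 mol %), Ph2SiH2 (0.55 equiv), toluene, 0 °C; THF, MeLi (1.1 equiv), 0 °C; acrolein, −78 °C; NH4Cl (aq)
Reagents that add atoms: acrolein, C=CC=O
Why: CuH-catalysed asymmetric conjugate reduction (the p-tol-BINAP–CuH complex delivers hydride to one enantioface of the enone and sets C5) gives the regiodefined silyl enol ether 9, MeLi releases the lithium enolate 10, and its aldol addition to acrolein occurs on the ring face opposite the C5 side chain (C9, trans) through a chair Zimmerman–Traxler transition state in which the ring-locked (E)-enolate gives the anti adduct (C10), any syn epimer being removed by chromatography.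

Step 4
Reactants: 11 anti aldol; 6 chlorotriethylsilane
Product: 12 bis-TES ketone (2S,3R)-3-[2-(triethylsilyloxy)ethyl]-2-[(1S)-1-(triethylsilyloxy)prop-2-en-1-yl]cyclopentan-1-one
Conditions: TESCl, imidazole, DMF, 0 °C
Reagents that add atoms: chlorotriethylsilane, CC[Si](Cl)(CC)CC
Why: Silylation of the aldol hydroxyl protects the β-hydroxy ketone against retro-aldol cleavage and dehydration in the base steps that follow.

Step 5
Reactants: 12 bis-TES ketone; 13 N-phenylbis(trifluoromethanesulfonimide)
Product: 15 C7=C8 enol triflate, via potassium enolate 14 (not isolated)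
Conditions: KN(SiMe3)2, THF, −78 °C; PhNTf2, −78 to −20 °C
Reagents that add atoms: N-phenylbis(trifluoromethanesulfonimide), O=S(=O)(N(c1ccccc1)S(=O)(=O)C(F)(F)F)C(F)(F)F
Why: Regioselective enol triflate formation: the bulky amide base removes a proton from the unhindered C7 methylene under kinetic control (the C9 methine is shielded by its two substituents) and enolate 14 is O-sulfonylated, leaving C9 untouched.

Step 6
Reactants: 15 C7=C8 enol triflate; 16 methylmagnesium bromide
Product: 17 bis-TES methylcyclopentene (5R,9R,10S)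
Conditions: MeMgBr, Fe(acac)3 (5 mol %), THF/NMP, −30 °C
Reagents that add atoms: methylmagnesium bromide, C[Mg]Br
Why: Iron-catalysed cross-coupling of an alkenyl triflate with a methyl Grignard reagent (Kumada-type coupling) installs the C8 methyl group without moving the C7=C8 double bond.

Step 7
Reactants: 17 bis-TES methylcyclopentene
Product: 18 C3 aldehyde (5R,9R,10S)
Conditions: (COCl)2, DMSO, CH2Cl2, −78 to −40 °C; Et3N, −78 to 0 °C
Reagents that add atoms: none
Why: Swern oxidation applied directly to the silyl ether: the chlorosulfonium reagent cleaves and oxidises the primary TES ether much faster than the hindered secondary one, so the C3 aldehyde forms without a separate deprotection.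

Step 8
Reactants: 18 C3 aldehyde; 19 dimethylmethylideneammonium iodide (Eschenmoser's salt)
Product: 20 C4-methylidene enal (5S,9R,10S)
Conditions: Eschenmoser's salt, Et3N, CH2Cl2, rt
Reagents that add atoms: dimethylmethylideneammonium iodide, C=[N+](C)C.[I-]
Why: Mannich reaction at C4 followed by elimination of dimethylamine (α-methylenation of an aldehyde) installs the C4 methylidene; the C5 hydrogen is cross-conjugated to the carbonyl and is not epimerised.

Step 9
Reactants: 20 C4-methylidene enal; 21 hex-1-yne
Product: 22 C3 alcohol (3S,5S,9R,10S) carrying an (E)-hex-1-enyl group at C3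
Conditions: hex-1-yne, Cy2BH, toluene, 0 °C to rt; Et2Zn, −78 °C; (−)-MIB (10 mol %); 20, −30 to 0 °C
Reagents that add atoms: hex-1-yne, CCCCC#C
Why: Catalytic asymmetric alkenylzinc addition (alkyne hydroboration, boron-to-zinc transmetalation, amino alcohol catalysis): the chiral zinc aminoalkoxide delivers the (E)-hexenyl group to the Si face of the aldehyde and sets C3 (S) by catalyst control, the remote C5 centre having little influence.

Step 10
Reactants: 22 C3 alcohol; 23 tert-butyldimethylsilyl trifluoromethanesulfonate
Product: 24 C3 TBS ether (3S,5S,9R,10S)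
Conditions: TBSOTf, 2,6-lutidine, CH2Cl2, −78 °C
Reagents that add atoms: tert-butyldimethylsilyl trifluoromethanesulfonate, CC(C)(C)[Si](C)(C)OS(=O)(=O)C(F)(F)F
Why: Silylation of the bis-allylic C3 alcohol with a silyl triflate at low temperature gives a TBS ether that survives the later removal of the TES group.

Step 11
Reactants: 24 C3 TBS ether
Product: 25 diene alcohol with free C10 hydroxyl (3S,5S,9R,10S)
Conditions: PPTS (0.2 equiv), MeOH/CH2Cl2, 0 °C
Reagents that add atoms: none
Why: Acid-catalysed methanolysis cleaves the triethylsilyl ether much faster than the bulkier tert-butyldimethylsilyl ether, so only the C10 hydroxyl is freed.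

Step 12
Reactants: 25 diene alcohol
Product: 26 trans-fused hydroazulene dienol (3S,5S,9R,10S)
Conditions: second-generation Grubbs catalyst (5 mol %), CH2Cl2 (5 mM), 40 °C
Reagents that add atoms: none
Why: Ring-closing metathesis: the catalyst loads at the terminal C10 vinyl group and closes onto the C3 alkenyl group with loss of hex-1-ene to form the seven-membered ring with the C1=C2 alkene, whereas closure onto the C4 methylidene would need a trans-fused bicyclo[3.3.0]octene; no stereocentre is formed.

Step 13
Reactants: 26 hydroazulene dienol; 27 ethyl prop-1-enyl ether; 28 N-bromosuccinimide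
Product: 29 bromoacetal (3S,5S,9R,10S)
Conditions: ethyl prop-1-enyl ether (4 equiv), NBS (1.3 equiv), CH2Cl2, −78 to −20 °C
Reagents that add atoms: ethyl prop-1-enyl ether, CC=COCC; N-bromosuccinimide, O=C1CCC(=O)N1Br
Why: Bromoacetalisation: NBS brominates the electron-rich enol ether and the oxocarbenium ion is trapped by the C10 hydroxyl, chemoselectively in the presence of the less nucleophilic ring alkenes; the acetal and bromide carbons are left as mixtures.

Step 14
Reactants: 29 bromoacetal
Product: 30 cis-fused bicyclic ethyl acetal (1R,3S,5S,9R,10S)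
Conditions: Bu3SnH (1.3 equiv, 0.03 M), Et3B (0.2 equiv), air, toluene, 0 °C to rt
Reagents that add atoms: none
Why: Et3B/O2 generates Bu3Sn•, which abstracts bromine from 29 to give the secondary Cα radical; this adds 5-exo-trig to C1 of the C1=C2 alkene, closing the five-membered acetal ring (O, C1', Cα, C1, C10) and forming the C1–Cα bond, and the resulting C2 radical is reduced by Bu3SnH (Ueno–Stork haloacetal radical cyclisation, the closest known reaction type, well established on cycloalkenyl bromoacetals). The three-atom O–C1'–Cα tether allows only cis fusion of the new ring to the seven-membered ring, so C1 is set by the C10 stereocentre: Cα is delivered to the face that carries the C10 oxygen, giving (1R). Cα is formed in a chair-like transition state that should favour the methyl group cis to C2 (the target configuration), but this bias is not relied upon, so 30 is written without a Cα descriptor and the centre is fixed in step 17. The step needs 5-exo closure to beat direct reduction of the Cα radical and 6-endo attack at C2, which the short acetal tether and the moderate tin hydride concentration secure. It also needs hydrogen transfer to the C2 radical to beat its 3-exo attack on the neighbouring C4 methylidene (homoallyl rearrangement), which initiation at low temperature and about 0.03 M Bu3SnH should secure. The C4 methylidene and the C7=C8 alkene cannot be reached by the tethered Cα radical, and the acetal and bromide carbons may enter as mixtures because both become trigonal later (lactone carbonyl, enolate).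

Step 15
Reactants: 30 cis-fused bicyclic ethyl acetal
Product: 31 lactol (Cα and lactol carbon as mixtures)
Conditions: 0.5 M HCl (aq), THF, 0 °C to rt
Reagents that add atoms: water, O
Why: Acid-catalysed hydrolysis of the 2-alkoxytetrahydrofuran acetal through the cyclic oxocarbenium ion is much faster than cleavage of the secondary TBS ether.

Step 16
Reactants: 31 lactol
Product: 32 γ-lactone (Cα epimers)
Conditions: TEMPO (0.2 equiv), PhI(OAc)2, CH2Cl2, rt
Reagents that add atoms: none
Why: TEMPO/PhI(OAc)2 oxidation of a lactol to the γ-lactone, mild enough for the alkenes and the silyl ether.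

Step 17
Reactants: 32 γ-lactone (Cα epimers)
Product: 34 γ-lactone (αS,1R,3S,5S,9R,10S), via lithium enolate 33 (not isolated)
Conditions: LiN(iPr)2, THF, −78 °C; 2,6-di-tert-butyl-4-methylphenol, THF, −78 °C
Reagents that add atoms: none
Why: Kinetic protonation of a lactone enolate: enolisation erases Cα and the bulky phenol delivers the proton to the convex face of the cis-fused bicycle (the face of the C1 and C10 hydrogens), which places the methyl group on the concave face, cis to C2, the (S) configuration required at Cα.

Step 18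
Reactants: 34 γ-lactone (αS); 35 N,O-dimethylhydroxylamine hydrochloride
Product: 36 hydroxy Weinreb amide
Conditions: MeNH(OMe)·HCl, AlMe3, CH2Cl2, 0 °C to rt
Reagents that add atoms: N,O-dimethylhydroxylamine hydrochloride, CNOC.Cl
Why: Aminolysis of the lactone with the aluminium amide of N,O-dimethylhydroxylamine (Weinreb amide formation) frees the C10 hydroxyl and leaves Cα untouched.

Step 19
Reactants: 36 hydroxy Weinreb amide; 23 tert-butyldimethylsilyl trifluoromethanesulfonate
Product: 37 silylated Weinreb amide
Conditions: TBSOTf, 2,6-lutidine, CH2Cl2, −78 to 0 °C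
Reagents that add atoms: tert-butyldimethylsilyl trifluoromethanesulfonate, CC(C)(C)[Si](C)(C)OS(=O)(=O)C(F)(F)F
Why: Silylation of the hindered C10 hydroxyl with a silyl triflate prevents relactonisation and masks C10–OH for the later acetylation at C1'.

Step 20
Reactants: 37 silylated Weinreb amide
Product: 38 Cα-methyl aldehyde
Conditions: iBu2AlH, THF, −78 °C; KNa tartrate (aq)
Reagents that add atoms: none
Why: iBu2AlH reduction of a Weinreb amide stops at the chelated tetrahedral intermediate and gives the aldehyde on work-up; it is used at once to avoid epimerisation at Cα.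

Step 21
Reactants: 39 3-methylbut-3-en-2-one; 40 chlorotrimethylsilane
Product: 41 silyl dienol ether 3-methyl-2-(trimethylsilyloxy)buta-1,3-diene
Conditions: LiN(iPr)2, Me3SiCl (premixed), THF, −78 °C
Reagents that add atoms: chlorotrimethylsilane, C[Si](C)(C)Cl
Why: Kinetic enolisation of the methyl ketone at its only enolisable α-position with in situ O-silylation gives the 2-silyloxydiene.

Step 22
Reactants: 38 Cα-methyl aldehyde; 41 silyl dienol ether
Product: 42 β-hydroxy enone (1'S)
Conditions: BF3·OEt2, CH2Cl2, −78 °C
Reagents that add atoms: 3-methyl-2-(trimethylsilyloxy)buta-1,3-diene, C=C(C)C(=C)O[Si](C)(C)C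
Why: BF3-mediated Mukaiyama aldol addition through an open transition state: Felkin–Anh attack anti to the large C1 substituent of the α-methyl aldehyde gives the C1' alcohol syn to the Cα methyl group, which is (1'S).

Step 23
Reactants: 42 β-hydroxy enone; 43 acetic anhydride
Product: 44 β-acetoxy enone
Conditions: Ac2O, pyridine, DMAP (cat.), CH2Cl2, 0 °C
Reagents that add atoms: acetic anhydride, CC(=O)OC(C)=O
Why: DMAP-catalysed acetylation of the only free hydroxyl at 0 °C, mild enough to avoid β-elimination of the β-acetoxy ketone.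

Step 24
Reactants: 44 β-acetoxy enone
Product: 45 bis-TBS ether of the target (3'R)
Conditions: (S)-Me-CBS oxazaborolidine (0.3 equiv), catecholborane, toluene, −78 °C
Reagents that add atoms: none
Why: CBS reduction: the oxazaborolidine–borane complex differentiates the isopropenyl group (large) from the C2' methylene (small) and delivers hydride to give the (3'R) allylic alcohol, syn to the C1' acetate, by catalyst control, while catecholborane leaves the alkenes and the acetate untouched.

Step 25
Reactants: 45 bis-TBS ether of the target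
Product: 46 target CNP0281601.4
Conditions: HF·pyridine, pyridine, THF, 0 °C to rt
Reagents that add atoms: none
Why: Fluoride-mediated cleavage of both TBS ethers with buffered HF·pyridine, which leaves the secondary acetate in place and does not promote acyl migration, gives the target.

**Compound list**

1 | 3-ethoxycyclopent-2-en-1-one | CCOC1=CC(=O)CC1 | starting material
2 | methyl acetate | COC(C)=O | starting material
3 | ester adduct: methyl 2-(3-ethoxy-1-hydroxycyclopent-2-en-1-yl)acetate (lithium alkoxide in the flask) | CCOC1=CC(O)(CC(=O)OC)CC1 | intermediate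
4 | diol enol ether: 2-(3-ethoxy-1-hydroxycyclopent-2-en-1-yl)ethan-1-ol (alkoxide in the flask) | CCOC1=CC(O)(CCO)CC1 | intermediate
5 | 3-(2-hydroxyethyl)cyclopent-2-en-1-one | O=C1C=C(CCO)CC1 | intermediate
6 | chlorotriethylsilane | CC[Si](Cl)(CC)CC | starting material
7 | 3-[2-(triethylsilyloxy)ethyl]cyclopent-2-en-1-one | O=C1C=C(CCO[Si](CC)(CC)CC)CC1 | intermediate
8 | acrolein (prop-2-enal) | C=CC=O | starting material
9 | diphenylsilyl bis-enol ether: diphenylbis{[(3R)-3-[2-(triethylsilyloxy)ethyl]cyclopent-1-en-1-yl]oxy}silane | CC[Si](CC)(CC)OCC[C@H]1CCC(O[Si](c2ccccc2)(c2ccccc2)OC2=C[C@@H](CCO[Si](CC)(CC)CC)CC2)=C1 | intermediate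
10 | lithium enolate: lithium (3R)-3-[2-(triethylsilyloxy)ethyl]cyclopent-1-en-1-olate | CC[Si](CC)(CC)OCC[C@H]1CCC(O[Li])=C1 | intermediate
11 | anti aldol: (2S,3R)-2-[(1S)-1-hydroxyprop-2-en-1-yl]-3-[2-(triethylsilyloxy)ethyl]cyclopentan-1-one (skeleton C5 R, C9 S, C10 S; C5/C9 trans, C9/C10 anti) | CC[Si](CC)(CC)OCC[C@H]1CCC(=O)[C@@H]1[C@@H](O)C=C | intermediate
12 | bis-TES ketone: (2S,3R)-3-[2-(triethylsilyloxy)ethyl]-2-[(1S)-1-(triethylsilyloxy)prop-2-en-1-yl]cyclopentan-1-one | CC[Si](CC)(CC)OCC[C@H]1CCC(=O)[C@@H]1[C@@H](O[Si](CC)(CC)CC)C=C | intermediate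
13 | N-phenylbis(trifluoromethanesulfonimide) | O=S(=O)(N(c1ccccc1)S(=O)(=O)C(F)(F)F)C(F)(F)F | starting material
14 | potassium enolate of 12 (C7=C8) | CC[Si](CC)(CC)OCC[C@H]1CC=C(O[K])[C@@H]1[C@@H](O[Si](CC)(CC)CC)C=C | intermediate
15 | C7=C8 enol triflate: (4R,5S)-4-[2-(triethylsilyloxy)ethyl]-5-[(1S)-1-(triethylsilyloxy)prop-2-en-1-yl]cyclopent-1-en-1-yl trifluoromethanesulfonate | CC[Si](CC)(CC)OCC[C@H]1CC=C(OS(=O)(=O)C(F)(F)F)[C@@H]1[C@@H](O[Si](CC)(CC)CC)C=C | intermediate
16 | methylmagnesium bromide | C[Mg]Br | starting material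
17 | bis-TES methylcyclopentene: triethyl({(1S)-1-[(1R,5R)-2-methyl-5-[2-(triethylsilyloxy)ethyl]cyclopent-2-en-1-yl]prop-2-en-1-yl}oxy)silane (skeleton 5R,9R,10S) | CC[Si](CC)(CC)OCC[C@H]1CC=C(C)[C@@H]1[C@@H](O[Si](CC)(CC)CC)C=C | intermediate
18 | C3 aldehyde: 2-[(1R,2R)-3-methyl-2-[(1S)-1-(triethylsilyloxy)prop-2-en-1-yl]cyclopent-3-en-1-yl]acetaldehyde | O=CC[C@H]1CC=C(C)[C@@H]1[C@@H](O[Si](CC)(CC)CC)C=C | intermediate
19 | dimethylmethylideneammonium iodide (Eschenmoser's salt) | C=[N+](C)C.[I-] | starting material
20 | C4-methylidene enal: 2-[(1S,2R)-3-methyl-2-[(1S)-1-(triethylsilyloxy)prop-2-en-1-yl]cyclopent-3-en-1-yl]prop-2-enal | O=CC(=C)[C@H]1CC=C(C)[C@@H]1[C@@H](O[Si](CC)(CC)CC)C=C | intermediate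
21 | hex-1-yne | CCCCC#C | starting material
22 | C3 alcohol: bis-allylic (3S) carbinol with (E)-hex-1-enyl at C3, C4 methylidene and C10 OTES (3S,5S,9R,10S) | CCCC/C=C/[C@H](O)C(=C)[C@H]1CC=C(C)[C@@H]1[C@@H](O[Si](CC)(CC)CC)C=C | intermediate
23 | tert-butyldimethylsilyl trifluoromethanesulfonate | CC(C)(C)[Si](C)(C)OS(=O)(=O)C(F)(F)F | starting material
24 | C3 TBS ether of 22 (3S,5S,9R,10S) | CCCC/C=C/[C@H](O[Si](C)(C)C(C)(C)C)C(=C)[C@H]1CC=C(C)[C@@H]1[C@@H](O[Si](CC)(CC)CC)C=C | intermediate
25 | diene alcohol: 24 with the C10 hydroxyl free (3S,5S,9R,10S) | CCCC/C=C/[C@H](O[Si](C)(C)C(C)(C)C)C(=C)[C@H]1CC=C(C)[C@@H]1[C@@H](O)C=C | intermediate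
26 | trans-fused hydroazulene dienol: C1=C2, C3 OTBS, C4 methylidene, C7=C8 with C8 methyl, C10 OH (3S,5S,9R,10S) | C1=C[C@H](O[Si](C)(C)C(C)(C)C)C(=C)[C@H]2CC=C(C)[C@@H]2[C@H]1O | intermediate
27 | ethyl prop-1-enyl ether (E/Z mixture) | CC=COCC | starting material
28 | N-bromosuccinimide | O=C1CCC(=O)N1Br | starting material
29 | bromoacetal: C10 O-(2-bromo-1-ethoxypropyl) ether of 26 (acetal and bromide carbons as mixtures) | C1=C[C@H](O[Si](C)(C)C(C)(C)C)C(=C)[C@H]2CC=C(C)[C@@H]2[C@H]1OC(OCC)C(C)Br | intermediate
30 | cis-fused bicyclic ethyl acetal (1R,3S,5S,9R,10S); mixture at Cα and at the acetal carbon, the (αS) component having the target configuration | CCOC1C(C)[C@H]2C[C@H](O[Si](C)(C)C(C)(C)C)C(=C)[C@H]3CC=C(C)[C@@H]3[C@H]2O1 | intermediate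
31 | lactol (Cα and lactol carbon as mixtures) | OC1C(C)[C@H]2C[C@H](O[Si](C)(C)C(C)(C)C)C(=C)[C@H]3CC=C(C)[C@@H]3[C@H]2O1 | intermediate
32 | cis-fused γ-lactone (Cα epimers) | O=C1C(C)[C@H]2C[C@H](O[Si](C)(C)C(C)(C)C)C(=C)[C@H]3CC=C(C)[C@@H]3[C@H]2O1 | intermediate
33 | lithium enolate of 32 | [Li]OC1=C(C)[C@H]2C[C@H](O[Si](C)(C)C(C)(C)C)C(=C)[C@H]3CC=C(C)[C@@H]3[C@H]2O1 | intermediate
34 | cis-fused γ-lactone, single epimer (αS,1R,3S,5S,9R,10S), methyl cis to C2 | O=C1[C@@H](C)[C@H]2C[C@H](O[Si](C)(C)C(C)(C)C)C(=C)[C@H]3CC=C(C)[C@@H]3[C@H]2O1 | intermediate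
35 | N,O-dimethylhydroxylamine hydrochloride | CNOC.Cl | starting material
36 | hydroxy Weinreb amide (C10 OH free) | CON(C)C(=O)[C@@H](C)[C@H]1C[C@H](O[Si](C)(C)C(C)(C)C)C(=C)[C@H]2CC=C(C)[C@@H]2[C@H]1O | intermediate
37 | silylated Weinreb amide (C3 and C10 OTBS) | CON(C)C(=O)[C@@H](C)[C@H]1C[C@H](O[Si](C)(C)C(C)(C)C)C(=C)[C@H]2CC=C(C)[C@@H]2[C@H]1O[Si](C)(C)C(C)(C)C | intermediate
38 | Cα-methyl aldehyde (C1' aldehyde; αS) | O=C[C@@H](C)[C@H]1C[C@H](O[Si](C)(C)C(C)(C)C)C(=C)[C@H]2CC=C(C)[C@@H]2[C@H]1O[Si](C)(C)C(C)(C)C | intermediate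
39 | 3-methylbut-3-en-2-one | CC(=O)C(C)=C | starting material
40 | chlorotrimethylsilane | C[Si](C)(C)Cl | starting material
41 | silyl dienol ether: 3-methyl-2-(trimethylsilyloxy)buta-1,3-diene | C=C(C)C(=C)O[Si](C)(C)C | intermediate
42 | β-hydroxy enone: C1' alcohol (1'S), C3' ketone | C=C(C)C(=O)C[C@H](O)[C@@H](C)[C@H]1C[C@H](O[Si](C)(C)C(C)(C)C)C(=C)[C@H]2CC=C(C)[C@@H]2[C@H]1O[Si](C)(C)C(C)(C)C | intermediate
43 | acetic anhydride | CC(=O)OC(C)=O | starting material
44 | β-acetoxy enone (C1' acetate) | C=C(C)C(=O)C[C@H](OC(C)=O)[C@@H](C)[C@H]1C[C@H](O[Si](C)(C)C(C)(C)C)C(=C)[C@H]2CC=C(C)[C@@H]2[C@H]1O[Si](C)(C)C(C)(C)C | intermediate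
45 | bis-TBS ether of the target (3'R,1'S,αS,1R,3S,5S,9R,10S) | C=C(C)[C@H](O)C[C@H](OC(C)=O)[C@@H](C)[C@H]1C[C@H](O[Si](C)(C)C(C)(C)C)C(=C)[C@H]2CC=C(C)[C@@H]2[C@H]1O[Si](C)(C)C(C)(C)C | intermediate
46 | CNP0281601.4 (3'R,1'S,αS,1R,3S,5S,9R,10S) | C=C(C)[C@H](O)C[C@H](OC(C)=O)[C@@H](C)[C@H]1C[C@H](O)C(=C)[C@H]2CC=C(C)[C@@H]2[C@H]1O | target

**Step count and risks**

Total step count: 25. Longest linear sequence: 24 steps (steps 1–20 and 22–25; step 21 prepares the silyl dienol ether 41 used in step 22).

The three steps most likely to fail: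

1. Step 14 (radical cyclisation). Process at risk: hydrogen transfer to the Cα radical before ring closure, or 3-exo attack of the C2 radical on the C4 methylidene before hydrogen transfer, followed by ring contraction. Fallback: the acceptor is turned into an enone, so that ring closure is polarity-matched and the radical formed is a stabilised α-keto radical that cannot rearrange. It sets out from 29. Bu4NF buffered with AcOH (THF, 0 °C) removes the silyl group to give the hydroxy bromoacetal F1. Dess–Martin periodinane (NaHCO3, CH2Cl2) gives the cross-conjugated dienone bromoacetal F2. Bu3SnH/Et3B/air closes the ring onto the enone β-carbon C1 to give the keto acetal F3. Luche reduction (NaBH4, CeCl3·7H2O, MeOH, −78 °C) gives the C3 alcohol F4; its facial selectivity is not predictable, so the C3 epimers are separated and the unwanted one is returned to F3 by oxidation. TBSOTf/2,6-lutidine then gives 30, where the route is rejoined.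

2. Step 3 (reduction–aldol). Process at risk: poor anti/syn selectivity at C10, because the closed transition state of a cyclopentanone enolate is only moderately biased; incomplete release of the enolate from the silyl enol ether is a second risk. Fallback: C10 is corrected by inversion instead of by transition-state control. It sets out from 7, with step 3 run as written and the syn aldol F5 (the C10 epimer of 11) collected by chromatography. Mitsunobu reaction with chloroacetic acid (PPh3, DIAD, toluene, 0 °C) gives the chloroacetate F6 with the C10 configuration of 11. Thiourea/NaHCO3 in EtOH removes the chloroacetyl group under nearly neutral conditions, so that the β-acyloxy ketone is not exposed to strong base, and returns 11.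

3. Step 9 (asymmetric alkenylation). Process at risk: insufficient facial selectivity of the alkenylzinc addition to the hindered 2-substituted acrolein, or competing ethyl transfer from zinc. Fallback: C3 is set by reagent-controlled ketone reduction. It sets out from 20. Lithium hex-1-ynide (hex-1-yne, n-BuLi, THF, −78 °C) gives the propargylic alcohol F7 as a C3 epimer mixture. Dess–Martin periodinane gives the ynone F8. CBS reduction with (R)-Me-CBS/catecholborane (alkynyl as the small group) gives the single propargylic alcohol F9. NaAlH2(OCH2CH2OMe)2 (THF, 0 °C) reduces the propargylic alkyne to the (E)-alkene and returns 22.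

Further compounds
F1 | step 14 | hydroxy bromoacetal: 29 without the C3 silyl group (3S,5S,9R,10S) | C1=C[C@H](O)C(=C)[C@H]2CC=C(C)[C@@H]2[C@H]1OC(OCC)C(C)Br
F2 | step 14 | cross-conjugated dienone bromoacetal: C3 ketone flanked by C1=C2 and C4 methylidene (5S,9R,10S) | C1=CC(=O)C(=C)[C@H]2CC=C(C)[C@@H]2[C@H]1OC(OCC)C(C)Br
F3 | step 14 | keto acetal: cis-fused bicyclic ethyl acetal with C3 ketone (1R,5S,9R,10S; Cα and acetal carbon as mixtures) | CCOC1C(C)[C@H]2CC(=O)C(=C)[C@H]3CC=C(C)[C@@H]3[C@H]2O1
F4 | step 14 | C3 alcohol of the bicyclic ethyl acetal (1R,3S,5S,9R,10S; Cα and acetal carbon as mixtures) | CCOC1C(C)[C@H]2C[C@H](O)C(=C)[C@H]3CC=C(C)[C@@H]3[C@H]2O1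
F5 | step 3 | syn aldol: C10 epimer of 11 | CC[Si](CC)(CC)OCC[C@H]1CCC(=O)[C@@H]1[C@H](O)C=C
F6 | step 3 | chloroacetate of 11 (C10 configuration of 11) | CC[Si](CC)(CC)OCC[C@H]1CCC(=O)[C@@H]1[C@@H](OC(=O)CCl)C=C
F7 | step 9 | propargylic alcohol: hex-1-ynyl carbinol at C3 (C3 epimers; 5S,9R,10S) | CCCCC#CC(O)C(=C)[C@H]1CC=C(C)[C@@H]1[C@@H](O[Si](CC)(CC)CC)C=C
F8 | step 9 | ynone: C3 ketone between the hex-1-ynyl group and the C4 methylidene | CCCCC#CC(=O)C(=C)[C@H]1CC=C(C)[C@@H]1[C@@H](O[Si](CC)(CC)CC)C=C
F9 | step 9 | propargylic alcohol, single C3 epimer with the spatial arrangement of (3S)-22 (formally 3R, the alkynyl group outranking C4) | CCCCC#C[C@H](O)C(=C)[C@H]1CC=C(C)[C@@H]1[C@@H](O[Si](CC)(CC)CC)C=C
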